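**Retrosynthetic overview**
1. Numbering: hydrindane C1–C7a (C7a bears CH3, C7 bears O, C4 bears =CH2). The bridge runs C3–C8(CH3)–C9(O)–C10–C11=C12(CH3)–C13(O)–C14–C5. α is the face that carries the 7a-methyl group and β is the opposite face.
2. Enabling feature: the eleven-membered ring C3–C3a–C4–C5–C14–C13–C12–C11–C10–C9–C8 contains a (Z)-2-methylpent-2-ene-1,5-diol unit, O–C13–C12(CH3)=C11–C10–C9–O, with (13R,9S) configuration. Its two carbinol carbons sit on arms of very different bulk (unbranched C14H2 on the α face, branched C8H(CH3) on the concave β face), which is the retron of a double allylboration.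
3. Key disconnection: C12–C13 and C9–C10 are cut together. This gives a C16 hydrindane dialdehyde and a four-carbon 1,3-diboron linchpin; after the ring closure only desilylation and threefold propionylation remain.
4. Dialdehyde: one Claisen rearrangement supplies C5–C14 and the C4 methylene, and one anionic oxy-Cope rearrangement sets C3 and C8. An anti-selective conjugate addition sets C7a, and a CBS reduction sets C7, the only core stereocentre made by catalysis.
5. Ring order: six-membered ring (bought), then five-membered ring (conjugate addition/aldol condensation), then eleven-membered ring (last).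

Key step: step 16

Assumption: commercial, predominantly trans crotyl chloride is enriched to the E isomer before use, and the kinetic hydroboration adduct 28 keeps its geometry (Bpin cis to CH2B(Ipc)2) below −25 °C.

**Step 1**
Reactants: 1 2-methylcyclohex-2-en-1-one
Product: 2 (S)-2-methylcyclohex-2-en-1-ol
Conditions: (R)-Me-CBS (10 mol %), catecholborane, toluene, −78 °C; aq. work-up
Reagents that add atoms: none
Why: Corey–Bakshi–Shibata reduction in which the 2-methylalkenyl arm acts as the large and the ring CH2 as the small ketone substituent, so the (R)-oxazaborolidine should set C7 as (S).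

**Step 2**
Reactants: 2 (S)-2-methylcyclohex-2-en-1-ol
Product: 3 (S)-tert-butyl[(2-methylcyclohex-2-en-1-yl)oxy]diphenylsilane
Conditions: TBDPSCl, imidazole, DMF, rt
Reagents that add atoms: tert-butyl(chloro)diphenylsilane, CC(C)(C)[Si](Cl)(c1ccccc1)c1ccccc1
Why: Standard silylation gives an acid-stable, bulky ether that later serves as the stereodirecting group, and the stereocentre is not touched.

**Step 3**
Reactants: 3 (S)-tert-butyl[(2-methylcyclohex-2-en-1-yl)oxy]diphenylsilane
Product: 4 (S)-4-(tert-butyldiphenylsilyloxy)-3-methylcyclohex-2-en-1-one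
Conditions: Rh2(cap)4 (1 mol %), t-BuOOH (70 % aq.), K2CO3, CH2Cl2, rt
Reagents that add atoms: tert-butyl hydroperoxide, CC(C)(C)OO
Why: Dirhodium caprolactamate/TBHP allylic oxidation should attack the ring CH2 next to the CH= terminus, the only unhindered secondary allylic position, and leave C7 untouched.

**Step 4**
Reactants: 4 (S)-4-(tert-butyldiphenylsilyloxy)-3-methylcyclohex-2-en-1-one; 5 [2-(1,3-dioxan-2-yl)ethyl]magnesium bromide
Product: 6 (3S,4S)-4-(tert-butyldiphenylsilyloxy)-3-[2-(1,3-dioxan-2-yl)ethyl]-3-methyl-1-(trimethylsilyloxy)cyclohex-1-ene (new chain trans to the silyloxy group)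
Conditions: CuBr·SMe2 (20 mol %), TMSCl, DMPU, THF, −78 → −30 °C; Et3N, pentane work-up
Reagents that add atoms: Grignard reagent 5, Br[Mg]CCC1OCCCO1; chlorotrimethylsilane, C[Si](C)(C)Cl
Why: In this copper-catalysed, TMSCl-accelerated conjugate addition of an acetal Grignard reagent the nucleophile should enter anti to the bulky γ-silyloxy group, which sets quaternary C7a with the methyl group cis to the C7 oxygen.

**Step 5**
Reactants: 6 silyl enol ether acetal
Product: 8 (7S,7aS)-7-(tert-butyldiphenylsilyloxy)-7a-methyl-1,2,5,6,7,7a-hexahydro-4H-inden-4-one, via keto aldehyde 7 (not isolated)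
Conditions: 2 M HCl, THF, 50 °C
Reagents that add atoms: water, O
Why: Acid hydrolysis of the enol ether and acetal unmasks 7, whose intramolecular aldol condensation through the C3a enol (5-exo closure, the only unstrained mode) forms the five-membered ring without touching C7 or C7a.

**Step 6**
Reactants: 8 bicyclic enone; 9 (E)-1-chlorobut-2-ene
Product: 10 tertiary alcohol 4β-[(E)-but-2-en-1-yl]-4α-hydroxy-7α-(tert-butyldiphenylsilyloxy)-7a-methyl-2,4,5,6,7,7a-hexahydro-1H-indene
Conditions: BaI2, lithium biphenylide, THF, rt; 9, −78 °C; then 8, −78 °C; aq. NH4Cl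
Reagents that add atoms: (E)-crotyl chloride 9, C/C=C/CCl
Why: Allylbarium addition is known to couple at the α-carbon with retention of E geometry and in 1,2-fashion with enones, and attack anti to the pseudoaxial 7a-methyl group should place the crotyl group on the β face (this carbinol centre is only a relay and disappears in step 7).

**Step 7**
Reactants: 10 crotyl carbinol
Product: 12 cis-fused ketone 3β-[(R)-but-3-en-2-yl]-7α-(tert-butyldiphenylsilyloxy)-7a-methyl-3aα-H-octahydro-4H-inden-4-one, via potassium enolate 11 (not isolated)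
Conditions: KH, 18-crown-6, THF, 0 °C → rt; aq. NH4Cl, −78 °C
Reagents that add atoms: none
Why: In this anionic oxy-Cope rearrangement the β-crotyl group can only reach the β face of C3, a chair transition state (the boat clashes with C7) with the E-methyl group equatorial should set C3 and C8 together, and kinetic protonation of enolate 11 from the α face, away from the new side chain, should set C3a (cis fusion).

**Step 8**
Reactants: 12 cis-hydrindanone
Product: 13 C4=C5 enol triflate of 12
Conditions: KHMDS, THF, −78 °C; PhNTf2, −78 → 0 °C; aq. NH4Cl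
Reagents that add atoms: N-phenylbis(trifluoromethanesulfonimide), O=S(=O)(N(c1ccccc1)S(=O)(=O)C(F)(F)F)C(F)(F)F
Why: Kinetic deprotonation at the C5 methylene rather than the hindered C3a methine, followed by O-sulfonylation, fixes the C4=C5 double bond and removes any later risk of epimerisation at C3a.

**Step 9**
Reactants: 13 enol triflate with vinyl side chain
Product: 15 enol triflate dimethyl acetal (C9 as CH(OMe)2 and C8 (S)), via aldehyde 14 (not isolated)
Conditions: O3, CH2Cl2/MeOH, −78 °C (indicator dye); Me2S; then HC(OMe)3, PPTS, rt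
Reagents that add atoms: ozone, [O-][O+]=O; trimethyl orthoformate, COC(OC)OC
Why: Ozonolysis is chemoselective for the vinyl group over the electron-poor enol triflate, and mild orthoformate acetalisation in the same flask masks the epimerisable C9 aldehyde without disturbing C8.

**Step 10**
Reactants: 15 enol triflate acetal; 16 (tributylstannyl)methanol
Product: 17 primary allylic alcohol (C4–CH2OH and C4=C5)
Conditions: Pd(PPh3)4 (8 mol %), LiCl, 1,4-dioxane, 100 °C
Reagents that add atoms: (tributylstannyl)methanol 16, OC[Sn](CCCC)(CCCC)CCCC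
Why: Stille coupling of an enol triflate with a hydroxymethylstannane installs the future exocyclic carbon in one step and creates no stereocentre.

**Step 11**
Reactants: 17 allylic alcohol; 18 butyl vinyl ether
Product: 20 aldehyde acetal (C4=CH2 and C5α–CH2CHO and C9 acetal), via allyl vinyl ether 19 (not isolated)
Conditions: 18 (solvent), Pd(OCOCF3)2 (5 mol %), 4,7-diphenyl-1,10-phenanthroline (5 mol %), Et3N (cat.), 75 °C; evaporate; o-xylene, 145 °C
Reagents that add atoms: butyl vinyl ether 18, C=COCCCC
Why: Pd(II)-catalysed vinyl ether exchange is followed by a thermal Claisen rearrangement in which allylic strain with the C4 substituent holds C3 and its side chain pseudoaxial on the β face, so the [3,3] shift should run on the α face and set C5 while it creates the C4 methylene group and the C13 aldehyde.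

**Step 12**
Reactants: 20 aldehyde acetal
Product: 21 dialdehyde 2-[7α-(tert-butyldiphenylsilyloxy)-7a-methyl-4-methylidene-3β-[(S)-1-oxopropan-2-yl]-3aα-H-octahydro-1H-inden-5α-yl]acetaldehyde
Conditions: PPTS (cat.), acetone/H2O 10:1, 40 °C
Reagents that add atoms: water, O
Why: In this mild acid-catalysed acetal hydrolysis the acid is weak enough that enolisation at C8, migration of the exocyclic alkene and loss of the TBDPS ether are not expected.

**Step 13**
Reactants: 22 but-2-yn-1-ol
Product: 23 but-2-yn-1-yl methyl carbonate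
Conditions: ClCO2Me, pyridine, CH2Cl2, 0 °C
Reagents that add atoms: methyl chloroformate, COC(=O)Cl
Why: This is a standard O-acylation of a primary propargylic alcohol.

**Step 14**
Reactants: 23 but-2-yn-1-yl methyl carbonate; 24 bis(pinacolato)diboron
Product: 25 2-(buta-2,3-dien-2-yl)-4,4,5,5-tetramethyl-1,3,2-dioxaborolane
Conditions: CuCl (5 mol %), KOt-Bu (5 mol %), Xantphos (5 mol %), THF, rt
Reagents that add atoms: bis(pinacolato)diboron 24, CC1(C)OB(OC1(C)C)B1OC(C)(C)C(C)(C)O1
Why: Copper(I)-catalysed SN2'-type borylation of a propargylic carbonate is a known route to substituted allenylboronates and forms no stereocentre.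

**Step 15**
Reactants: 26 (+)-α-pinene
Product: 27 (−)-diisopinocampheylborane
Conditions: BH3·SMe2, THF, 0 °C; crystallisation
Reagents that add atoms: borane–dimethyl sulfide, C[S+](C)[BH3-]
Why: Hydroboration of α-pinene from the face opposite the gem-dimethyl bridge stops at the dialkylborane, and crystallisation should raise its enantiomeric purity.

**Step 16**
Reactants: 21 dialdehyde; 25 allenylboronate; 27 (−)-diisopinocampheylborane
Product: 31 macrocyclic (9S,13R)-diol with 7-O-TBDPS group, via linchpin allylborane 28 (not isolated), via tertiary allylboronate 29 (not isolated), via macrocyclic boron ester 30 (not isolated)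
Conditions: 25 + 27, toluene, −40 → −25 °C; 21 (1.0 equiv), toluene, −78 °C; dilute to 1 mM, BF3·OEt2 (20 mol %), −78 → −30 °C; pH 7 buffer, 30 % H2O2, 0 °C
Reagents that add atoms: allenylboronate 25, C=C=C(C)B1OC(C)(C)C(C)(C)O1; diisopinocampheylborane 27, B([C@@H]1C[C@@H]2C[C@H]([C@H]1C)C2(C)C)[C@@H]1C[C@@H]2C[C@H]([C@H]1C)C2(C)C
Why: Proposed new method: kinetic hydroboration of allene 25 by 27 from the methyl side gives linchpin 28 (Bpin cis to CH2B(Ipc)2), whose dialkylallylborane end adds through a closed chair to the C13 aldehyde of 21 to give the α-tertiary allylboronate 29, and the BF3-activated pinacol boronate of 29 then adds intramolecularly, again through a chair with allylic transposition, to the C9 aldehyde, so that C12–C13 and C9–C10 form in one flask and oxidative work-up of 30 frees diol 31. The closest known reaction type is the intermolecular one-pot allene hydroboration/double allylboration that joins two different aldehydes to (Z)-2-methylpent-2-ene-1,5-diols of this same relative configuration; what is new is that both aldehydes belong to one molecule and that the second allylboration must close a medium ring. Only the eleven-membered ring is closed, by 11-exo-trig attack of C10 on the C9 carbonyl (a formal [8+3] annulation), and the B–O–C9–C10–C11–C12 chair is fused to the forming ring through the axial C13 and the equatorial C8 substituents, which lie on the same side of the allyl unit at an estimated 4–5 Å, a gap that the C14–C5–C4–C3a–C3 segment can span. C13 (R) is set by the Ipc ligands derived from (+)-α-pinene, the transient C12 boronate centre by the geometry of 28 (methyl equatorial, Bpin axial), C9 (S) by 1,3-chirality transfer from C12 in accord with the Felkin–Anh preference of C8, and the Z alkene by the axial position of the C13 branch, which is also the one the tether favours. The step needs site selectivity (C13 aldehyde first) and ring closure ahead of oligomerisation: the first is secured by the contrast between the unbranched C14H2–CHO arm on the open α face and the α-branched C8(CH3)–CHO arm buried on the concave β face toward a reagent that must build a fully substituted carbon, and the second by the low uncatalysed reactivity of 29, which allows dilution before BF3·OEt2 is added.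

**Step 17**
Reactants: 31 macrocyclic diol silyl ether
Product: 32 macrocyclic C7/C9/C13 triol
Conditions: TBAF, THF, 45 °C
Reagents that add atoms: none
Why: Fluoride-induced silyl ether cleavage touches no other group at this stage, since no base-labile group is present and no stereocentre is affected.

**Step 18**
Reactants: 32 triol
Product: 33 target tripropionate CNP0315827.1
Conditions: (EtCO)2O, DMAP, Et3N, CH2Cl2, rt → 40 °C
Reagents that add atoms: propionic anhydride, CCC(=O)OC(=O)CC
Why: DMAP-catalysed acylation esterifies all three secondary alcohols at oxygen, so every configuration is retained.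

**Compound list**
1 | 2-methylcyclohex-2-en-1-one | CC1=CCCCC1=O | starting material
2 | (S)-2-methylcyclohex-2-en-1-ol | C1CC[C@H](O)C(C)=C1 | intermediate
3 | (S)-TBDPS ether of 2 | C1CC[C@H](O[Si](c2ccccc2)(c2ccccc2)C(C)(C)C)C(C)=C1 | intermediate
4 | (S)-4-(tert-butyldiphenylsilyloxy)-3-methylcyclohex-2-en-1-one | O=C1CC[C@H](O[Si](c2ccccc2)(c2ccccc2)C(C)(C)C)C(C)=C1 | intermediate
5 | [2-(1,3-dioxan-2-yl)ethyl]magnesium bromide | Br[Mg]CCC1OCCCO1 | starting material
6 | TMS enol ether of the conjugate adduct | C[Si](C)(C)OC=1CC[C@H](O[Si](c2ccccc2)(c2ccccc2)C(C)(C)C)[C@@](C)(CCC2OCCCO2)C=1 | intermediate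
7 | 3-[(1S,2S)-2-(tert-butyldiphenylsilyloxy)-1-methyl-5-oxocyclohexyl]propanal | O=C1CC[C@H](O[Si](c2ccccc2)(c2ccccc2)C(C)(C)C)[C@@](C)(CCC=O)C1 | intermediate
8 | bicyclic enone | O=C1CC[C@H](O[Si](c3ccccc3)(c3ccccc3)C(C)(C)C)[C@@]2(C)CCC=C12 | intermediate
9 | (E)-1-chlorobut-2-ene | C/C=C/CCl | starting material
10 | β-crotyl tertiary alcohol | C/C=C/C[C@@]1(O)CC[C@H](O[Si](c3ccccc3)(c3ccccc3)C(C)(C)C)[C@@]2(C)CCC=C12 | intermediate
11 | potassium enolate from the oxy-Cope rearrangement | [K+].[O-]C=1CC[C@H](O[Si](c3ccccc3)(c3ccccc3)C(C)(C)C)[C@@]2(C)CC[C@@H]([C@H](C)C=C)C=12 | intermediate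
12 | cis-hydrindanone with β-but-3-en-2-yl group | O=C1CC[C@H](O[Si](c3ccccc3)(c3ccccc3)C(C)(C)C)[C@@]2(C)CC[C@@H]([C@H](C)C=C)[C@@H]12 | intermediate
13 | enol triflate | O=S(=O)(OC1=CC[C@H](O[Si](c3ccccc3)(c3ccccc3)C(C)(C)C)[C@@]2(C)CC[C@@H]([C@H](C)C=C)[C@@H]12)C(F)(F)F | intermediate
14 | enol triflate aldehyde | O=S(=O)(OC1=CC[C@H](O[Si](c3ccccc3)(c3ccccc3)C(C)(C)C)[C@@]2(C)CC[C@@H]([C@H](C)C=O)[C@@H]12)C(F)(F)F | intermediate
15 | enol triflate dimethyl acetal | O=S(=O)(OC1=CC[C@H](O[Si](c3ccccc3)(c3ccccc3)C(C)(C)C)[C@@]2(C)CC[C@@H]([C@H](C)C(OC)OC)[C@@H]12)C(F)(F)F | intermediate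
16 | (tributylstannyl)methanol | OC[Sn](CCCC)(CCCC)CCCC | starting material
17 | allylic alcohol | OCC1=CC[C@H](O[Si](c3ccccc3)(c3ccccc3)C(C)(C)C)[C@@]2(C)CC[C@@H]([C@H](C)C(OC)OC)[C@@H]12 | intermediate
18 | butyl vinyl ether | C=COCCCC | starting material
19 | allyl vinyl ether | C=COCC1=CC[C@H](O[Si](c3ccccc3)(c3ccccc3)C(C)(C)C)[C@@]2(C)CC[C@@H]([C@H](C)C(OC)OC)[C@@H]12 | intermediate
20 | Claisen aldehyde acetal | C=C1[C@H](CC=O)C[C@H](O[Si](c3ccccc3)(c3ccccc3)C(C)(C)C)[C@@]2(C)CC[C@@H]([C@H](C)C(OC)OC)[C@@H]12 | intermediate
21 | dialdehyde | C=C1[C@H](CC=O)C[C@H](O[Si](c3ccccc3)(c3ccccc3)C(C)(C)C)[C@@]2(C)CC[C@@H]([C@H](C)C=O)[C@@H]12 | intermediate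
22 | but-2-yn-1-ol | CC#CCO | starting material
23 | but-2-yn-1-yl methyl carbonate | CC#CCOC(=O)OC | intermediate
24 | bis(pinacolato)diboron | CC1(C)OB(OC1(C)C)B1OC(C)(C)C(C)(C)O1 | starting material
25 | 1-methylallenylboronic acid pinacol ester | C=C=C(C)B1OC(C)(C)C(C)(C)O1 | intermediate
26 | (+)-α-pinene | CC1=CC[C@@H]2C[C@H]1C2(C)C | starting material
27 | (−)-diisopinocampheylborane | B([C@@H]1C[C@@H]2C[C@H]([C@H]1C)C2(C)C)[C@@H]1C[C@@H]2C[C@H]([C@H]1C)C2(C)C | intermediate
28 | linchpin γ-boryl-γ-methylallylborane (Bpin cis to CH2B) | C/C(B1OC(C)(C)C(C)(C)O1)=C/CB([C@@H]1C[C@@H]2C[C@H]([C@H]1C)C2(C)C)[C@@H]1C[C@@H]2C[C@H]([C@H]1C)C2(C)C | intermediate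
29 | tertiary allylboronate after the first allylboration | C=C1[C@H](C[C@@H](OB([C@@H]3C[C@@H]4C[C@H]([C@H]3C)C4(C)C)[C@@H]3C[C@@H]4C[C@H]([C@H]3C)C4(C)C)[C@](C)(B3OC(C)(C)C(C)(C)O3)C=C)C[C@H](O[Si](c3ccccc3)(c3ccccc3)C(C)(C)C)[C@@]2(C)CC[C@@H]([C@H](C)C=O)[C@@H]12 | intermediate
30 | macrocyclic borinate/borate ester | C=C1[C@H]2C[C@H](O[Si](c4ccccc4)(c4ccccc4)C(C)(C)C)[C@@]3(C)CC[C@@H]([C@H](C)[C@@H](OB4OC(C)(C)C(C)(C)O4)C/C=C(/C)[C@H](OB([C@@H]4C[C@@H]5C[C@H]([C@H]4C)C5(C)C)[C@@H]4C[C@@H]5C[C@H]([C@H]4C)C5(C)C)C2)[C@@H]13 | intermediate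
31 | macrocyclic diol, 7-O-TBDPS | C=C1[C@H]2C[C@H](O[Si](c4ccccc4)(c4ccccc4)C(C)(C)C)[C@@]3(C)CC[C@@H]([C@H](C)[C@@H](O)C/C=C(/C)[C@H](O)C2)[C@@H]13 | intermediate
32 | macrocyclic triol | C=C1[C@H]2C[C@H](O)[C@@]3(C)CC[C@@H]([C@H](C)[C@@H](O)C/C=C(/C)[C@H](O)C2)[C@@H]13 | intermediate
33 | CNP0315827.1 (tripropionate) | C=C1[C@H]2C[C@H](OC(=O)CC)[C@@]3(C)CC[C@@H]([C@H](C)[C@@H](OC(=O)CC)C/C=C(/C)[C@H](OC(=O)CC)C2)[C@@H]13 | target

**Step count**
Total step count: 18.
Longest linear sequence: 15 (steps 1–12 and 16–18).

**Steps most likely to fail**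

Step 16.
- Site selection between the two aldehydes may erode.
- Oligomerisation may outrun ring closure.
- The linchpin may isomerise by a boratropic shift before it adds.
- The Lewis acid may trigger a carbonyl-ene reaction of the C9 aldehyde with the C4 methylene group.

The fallback sets out from 21 and returns at 31, using known chemistry only. A catalytic asymmetric Nozaki–Hiyama–Kishi coupling of 21 with 2-iodopropene (CrCl2/NiCl2, chiral sulfonamide ligand) at the unhindered C13 aldehyde would give the (13R)-isopropenyl carbinol aldehyde F1. Brown allylation of the remaining C9 aldehyde with (−)-Ipc2B(allyl) would give the (9S,13R)-diene diol F2. Ring-closing metathesis (second-generation Ru–NHC catalyst, high dilution, toluene, 80 °C) would then close C11=C12, with ring strain expected to favour the Z alkene, and deliver 31.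

Step 6.
- The barium reagent may leak to γ-attack.
- It may lose its E geometry.
- It may enolise the ketone.

The fallback sets out from 8 and returns at 10. Addition of allylmagnesium bromide/CeCl3 (no regiochemical issue, same β-face attack) would give the β-allyl tertiary alcohol F3. Cross metathesis of F3 with but-2-ene (second-generation Ru–NHC catalyst, CH2Cl2, 40 °C) would convert the allyl into the (E)-crotyl group of 10. The trisubstituted ring alkene should stay inert, and the minor Z isomer would be removed by chromatography.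

Step 4.
- Addition to the fully substituted β-carbon next to the silyloxy group may be slow.
- 1,2-Addition, enolisation or poor facial selectivity could then take over.

**Further compounds**
F1 | step 16 | (13R)-isopropenyl carbinol aldehyde | C=C1[C@H](C[C@@H](O)C(C)=C)C[C@H](O[Si](c3ccccc3)(c3ccccc3)C(C)(C)C)[C@@]2(C)CC[C@@H]([C@H](C)C=O)[C@@H]12
F2 | step 16 | (9S,13R)-diene diol | C=C1[C@H](C[C@@H](O)C(C)=C)C[C@H](O[Si](c3ccccc3)(c3ccccc3)C(C)(C)C)[C@@]2(C)CC[C@@H]([C@H](C)[C@@H](O)CC=C)[C@@H]12
F3 | step 6 | β-allyl tertiary alcohol | C=CC[C@@]1(O)CC[C@H](O[Si](c3ccccc3)(c3ccccc3)C(C)(C)C)[C@@]2(C)CCC=C12
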